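**Plan**
- Retrosynthesis, cut 1: the exocyclic C–N bond from the 2-amino nitrogen to C4 of the methylated imidazoledione (back to a 2-aminoimidazole and 1-methylparabanic acid). Cut 2: the C2–N bond (back to a 2-chloroimidazole and, one step earlier, an imidazole 3-oxide).
- Cut 3 (key): N3–C2 and N1–C5 of the imidazole. N1(CH3)–C2H is an N-methylmethanimine unit, and C4/C5 with their two unlike benzyl groups are an α-hydroxyimino ketone whose oxime carbon becomes C4.
- Cut 4: the ketone C–CH2Ar bond, back to an O-silyl oxime Weinreb amide and a benzylic Grignard reagent.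
- Forward: the two arms are joined to the open chain, the imidazole ring closes as its 3-oxide, the N-oxide is spent on chlorinating C2, nitrogen is brought in by cross-coupling, the phenol is unmasked, and the ready-made imidazoledione ring is attached last.
- Stereochemistry: the target has no stereocentre; the only stereo-element on the way, the oxime geometry, disappears in the ring closure.

Key step: step 9

Assumption: oximes 6, 7, 8, 10 and 11 are drawn as the E isomers (oxygen on nitrogen anti to the carbonyl), the usual geometry of arylpyruvic acid oximes; any Z isomer is carried along. Compounds 1, 5, 12 and 19 are taken as purchasable.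

Step 1
Reactants: 1 2-hydroxy-3,4-dimethoxybenzaldehyde
Product: 2 2-(benzyloxy)-3,4-dimethoxybenzaldehyde
Conditions: BnBr, K2CO3, DMF, 60 °C
Reagents that add atoms: benzyl bromide BrCc1ccccc1
Why: Williamson ether synthesis, in which the phenoxide formed with K2CO3 is alkylated by benzyl bromide while the aldehyde is inert.

Step 2
Reactants: 2 2-(benzyloxy)-3,4-dimethoxybenzaldehyde
Product: 3 [2-(benzyloxy)-3,4-dimethoxyphenyl]methanol
Conditions: NaBH4, MeOH, 0 °C to rt
Reagents that add atoms: none
Why: Borohydride reduction of an aromatic aldehyde is chemoselective and leaves the benzyl and methyl ethers untouched.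

Step 3
Reactants: 3 [2-(benzyloxy)-3,4-dimethoxyphenyl]methanol
Product: 4 2-(benzyloxy)-1-(chloromethyl)-3,4-dimethoxybenzene
Conditions: SOCl2, CH2Cl2, 0 °C to rt, used without storage
Reagents that add atoms: thionyl chloride O=S(Cl)Cl
Why: Chlorodehydroxylation of an electron-rich benzylic alcohol through its chlorosulfite is fast at low temperature, and immediate use avoids solvolysis of the labile chloride.

Step 4
Reactants: 5 4-methoxyphenylpyruvic acid
Product: 6 (2E)-2-(hydroxyimino)-3-(4-methoxyphenyl)propanoic acid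
Conditions: NH2OH·HCl, NaOAc, EtOH/H2O, rt
Reagents that add atoms: hydroxylamine hydrochloride Cl.NO
Why: Oxime condensation of an α-keto acid in acetate buffer should be fast and give the thermodynamically preferred E oxime, as is general for arylpyruvic acids.

Step 5
Reactants: 6 (2E)-2-(hydroxyimino)-3-(4-methoxyphenyl)propanoic acid
Product: 7 (2E)-2-(hydroxyimino)-N-methoxy-3-(4-methoxyphenyl)-N-methylpropanamide
Conditions: MeNHOMe·HCl, EDC·HCl, HOBt, N-methylmorpholine, CH2Cl2, 0 °C to rt
Reagents that add atoms: N,O-dimethylhydroxylamine hydrochloride CNOC.Cl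
Why: Carbodiimide/HOBt amide coupling (Weinreb amide formation), in which the active ester should be taken by the α-effect amine faster than by the oxime hydroxyl, as in known couplings of unprotected 2-(hydroxyimino)-3-arylpropanoic acids with amines.

Step 6
Reactants: 7 (2E)-2-(hydroxyimino)-N-methoxy-3-(4-methoxyphenyl)-N-methylpropanamide
Product: 8 (2E)-2-({[tert-butyl(dimethyl)silyl]oxy}imino)-N-methoxy-3-(4-methoxyphenyl)-N-methylpropanamide
Conditions: TBSCl, imidazole, DMF, rt
Reagents that add atoms: tert-butyldimethylsilyl chloride CC(C)(C)[Si](C)(C)Cl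
Why: O-Silylation of the oxime removes the only acidic proton before the organomagnesium step and gives an oxime ether that fluoride cleaves later.

Step 7
Reactants: 4 2-(benzyloxy)-1-(chloromethyl)-3,4-dimethoxybenzene; 8 (2E)-2-({[tert-butyl(dimethyl)silyl]oxy}imino)-N-methoxy-3-(4-methoxyphenyl)-N-methylpropanamide
Product: 10 (3E)-1-[2-(benzyloxy)-3,4-dimethoxyphenyl]-3-({[tert-butyl(dimethyl)silyl]oxy}imino)-4-(4-methoxyphenyl)butan-2-one, via [2-(benzyloxy)-3,4-dimethoxybenzyl]magnesium chloride 9 (not isolated)
Conditions: Mg turnings, THF, 0 °C, slow addition of 4; then 8, THF, −78 to 0 °C; aq. NH4Cl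
Reagents that add atoms: none
Why: Grignard formation followed by Weinreb ketone synthesis, in which the chelated tetrahedral adduct prevents over-addition and the O-silyl oxime ether is too weak an electrophile to compete.

Step 8
Reactants: 10 (3E)-1-[2-(benzyloxy)-3,4-dimethoxyphenyl]-3-({[tert-butyl(dimethyl)silyl]oxy}imino)-4-(4-methoxyphenyl)butan-2-one
Product: 11 (3E)-1-[2-(benzyloxy)-3,4-dimethoxyphenyl]-3-(hydroxyimino)-4-(4-methoxyphenyl)butan-2-one
Conditions: TBAF, AcOH, THF, 0 °C
Reagents that add atoms: none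
Why: Fluoride desilylation of the oxime silyl ether, buffered with acetic acid so that the enolisable α-hydroxyimino ketone is not exposed to basic fluoride.

Step 9
Reactants: 11 (3E)-1-[2-(benzyloxy)-3,4-dimethoxyphenyl]-3-(hydroxyimino)-4-(4-methoxyphenyl)butan-2-one; 12 1,3,5-trimethyl-1,3,5-triazinane
Product: 14 5-[2-(benzyloxy)-3,4-dimethoxybenzyl]-4-(4-methoxybenzyl)-1-methyl-1H-imidazole 3-oxide, via N-methylmethanimine 13 (not isolated)
Conditions: 12 (0.4 equiv, corresponding to 1.2 equiv of 13), EtOH, reflux
Reagents that add atoms: none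
Why: On heating, each molecule of the cyclic trimer 12 releases three molecules of N-methylmethanimine 13, and the oxime nitrogen of 11 adds to the imine carbon, forming N3–C2 and an N-(methylaminomethyl) nitrone. The secondary amine then attacks the neighbouring ketone in a 5-exo-trig closure (N1–C5), and loss of water with a proton shift from C2 aromatises the ring to the imidazole 3-oxide. The closest known reaction type is the condensation of α-hydroxyimino ketones with formaldimines, used as their hexahydro-1,3,5-triazine trimers, to 2-unsubstituted imidazole 3-oxides. No stereocentre is formed, and the oxime geometry is lost; the E oxime has its nitrogen lone pair on the ketone side, so the aminomethyl arm is delivered next to the carbonyl. The selectivity needed is the placement of the N-methyl group, and it is secured by the substrate: the oxime carbon carries the 4-methoxybenzyl group and becomes C4, while the ketone carbon carries the trioxygenated benzyl group and becomes C5 next to N-methyl. The oxime oxygen remains as the N-oxide, which activates C2 for the next step.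

Step 10
Reactants: 14 5-[2-(benzyloxy)-3,4-dimethoxybenzyl]-4-(4-methoxybenzyl)-1-methyl-1H-imidazole 3-oxide
Product: 15 5-[2-(benzyloxy)-3,4-dimethoxybenzyl]-2-chloro-4-(4-methoxybenzyl)-1-methyl-1H-imidazole
Conditions: POCl3, CHCl3, 0 °C to reflux; aq. NaHCO3
Reagents that add atoms: phosphoryl chloride O=P(Cl)(Cl)Cl
Why: Deoxygenative chlorination of an azole N-oxide, in which O-phosphorylation makes C2 electrophilic, chloride adds there and elimination of dichlorophosphate with the C2 proton gives the 2-chloroimidazole, the known outcome for 2-unsubstituted imidazole 3-oxides; benzyl aryl ethers tolerate POCl3, as in Bischler–Napieralski cyclisations.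

Step 11
Reactants: 15 5-[2-(benzyloxy)-3,4-dimethoxybenzyl]-2-chloro-4-(4-methoxybenzyl)-1-methyl-1H-imidazole
Product: 17 5-[2-(benzyloxy)-3,4-dimethoxybenzyl]-4-(4-methoxybenzyl)-1-methyl-1H-imidazol-2-amine, via N-(diphenylmethylene)imidazol-2-amine 16 (not isolated)
Conditions: Ph2C=NH, Pd2(dba)3, tBuBrettPhos, NaOtBu, toluene, 100 °C; then 1 M HCl, THF, rt
Reagents that add atoms: benzophenone imine N=C(c1ccccc1)c1ccccc1
Why: Buchwald–Hartwig amination with benzophenone imine as ammonia surrogate, in which the bulky electron-rich biarylphosphine helps zerovalent palladium insert into the C2–Cl bond, and mild aqueous acid then hydrolyses the diphenylmethylene group without touching the benzyl ether.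

Step 12
Reactants: 17 5-[2-(benzyloxy)-3,4-dimethoxybenzyl]-4-(4-methoxybenzyl)-1-methyl-1H-imidazol-2-amine
Product: 18 6-{[2-amino-4-(4-methoxybenzyl)-1-methyl-1H-imidazol-5-yl]methyl}-2,3-dimethoxyphenol
Conditions: H2 (1 atm), 10% Pd/C, MeOH, rt
Reagents that add atoms: none
Why: Catalytic hydrogenolysis of a benzyl aryl ether is selective here because the methyl ethers, the 2-aminoimidazole and the benzylic CH2 links are inert under one atmosphere of hydrogen.

Step 13
Reactants: 18 6-{[2-amino-4-(4-methoxybenzyl)-1-methyl-1H-imidazol-5-yl]methyl}-2,3-dimethoxyphenol; 19 1-methylimidazolidine-2,4,5-trione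
Product: 21 pyronaamidine, via 1-methyl-4-(trimethylsilyloxy)imidazole-2,5-dione 20 (not isolated)
Conditions: 19, N,O-bis(trimethylsilyl)acetamide (BSA), MeCN, reflux; then 18, toluene, reflux; MeOH work-up
Reagents that add atoms: none
Why: Addition–elimination condensation of a 2-aminoimidazole with silyl-activated 1-methylparabanic acid, known for related 2-aminoimidazole alkaloids, in which the amine adds to the silyl imidate carbon C4 of 20 and trimethylsilanolate leaves, while any transient silylation of the phenol is undone by methanol.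

**Compound list**
1 | 2-hydroxy-3,4-dimethoxybenzaldehyde | COc1ccc(C=O)c(O)c1OC | starting material
2 | 2-(benzyloxy)-3,4-dimethoxybenzaldehyde | COc1ccc(C=O)c(OCc2ccccc2)c1OC | intermediate
3 | [2-(benzyloxy)-3,4-dimethoxyphenyl]methanol | COc1ccc(CO)c(OCc2ccccc2)c1OC | intermediate
4 | 2-(benzyloxy)-1-(chloromethyl)-3,4-dimethoxybenzene | COc1ccc(CCl)c(OCc2ccccc2)c1OC | intermediate
5 | 4-methoxyphenylpyruvic acid | COc1ccc(CC(=O)C(=O)O)cc1 | starting material
6 | (2E)-2-(hydroxyimino)-3-(4-methoxyphenyl)propanoic acid | COc1ccc(C/C(=N\O)C(=O)O)cc1 | intermediate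
7 | (2E)-2-(hydroxyimino)-N-methoxy-3-(4-methoxyphenyl)-N-methylpropanamide | COc1ccc(C/C(=N\O)C(=O)N(C)OC)cc1 | intermediate
8 | (2E)-2-({[tert-butyl(dimethyl)silyl]oxy}imino)-N-methoxy-3-(4-methoxyphenyl)-N-methylpropanamide | COc1ccc(C/C(=N\O[Si](C)(C)C(C)(C)C)C(=O)N(C)OC)cc1 | intermediate
9 | [2-(benzyloxy)-3,4-dimethoxybenzyl]magnesium chloride | COc1ccc(C[Mg]Cl)c(OCc2ccccc2)c1OC | intermediate
10 | (3E)-1-[2-(benzyloxy)-3,4-dimethoxyphenyl]-3-({[tert-butyl(dimethyl)silyl]oxy}imino)-4-(4-methoxyphenyl)butan-2-one | COc1ccc(C/C(=N\O[Si](C)(C)C(C)(C)C)C(=O)Cc2ccc(OC)c(OC)c2OCc2ccccc2)cc1 | intermediate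
11 | (3E)-1-[2-(benzyloxy)-3,4-dimethoxyphenyl]-3-(hydroxyimino)-4-(4-methoxyphenyl)butan-2-one | COc1ccc(C/C(=N\O)C(=O)Cc2ccc(OC)c(OC)c2OCc2ccccc2)cc1 | intermediate
12 | 1,3,5-trimethyl-1,3,5-triazinane | CN1CN(C)CN(C)C1 | starting material
13 | N-methylmethanimine | CN=C | intermediate
14 | 5-[2-(benzyloxy)-3,4-dimethoxybenzyl]-4-(4-methoxybenzyl)-1-methyl-1H-imidazole 3-oxide | COc1ccc(Cc2c(Cc3ccc(OC)c(OC)c3OCc3ccccc3)n(C)c[n+]2[O-])cc1 | intermediate
15 | 5-[2-(benzyloxy)-3,4-dimethoxybenzyl]-2-chloro-4-(4-methoxybenzyl)-1-methyl-1H-imidazole | COc1ccc(Cc2nc(Cl)n(C)c2Cc2ccc(OC)c(OC)c2OCc2ccccc2)cc1 | intermediate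
16 | N-{5-[2-(benzyloxy)-3,4-dimethoxybenzyl]-4-(4-methoxybenzyl)-1-methyl-1H-imidazol-2-yl}-1,1-diphenylmethanimine | COc1ccc(Cc2nc(N=C(c3ccccc3)c3ccccc3)n(C)c2Cc2ccc(OC)c(OC)c2OCc2ccccc2)cc1 | intermediate
17 | 5-[2-(benzyloxy)-3,4-dimethoxybenzyl]-4-(4-methoxybenzyl)-1-methyl-1H-imidazol-2-amine | COc1ccc(Cc2nc(N)n(C)c2Cc2ccc(OC)c(OC)c2OCc2ccccc2)cc1 | intermediate
18 | 6-{[2-amino-4-(4-methoxybenzyl)-1-methyl-1H-imidazol-5-yl]methyl}-2,3-dimethoxyphenol | COc1ccc(Cc2nc(N)n(C)c2Cc2ccc(OC)c(OC)c2O)cc1 | intermediate
19 | 1-methylimidazolidine-2,4,5-trione (1-methylparabanic acid) | CN1C(=O)NC(=O)C1=O | starting material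
20 | 1-methyl-4-[(trimethylsilyl)oxy]-1H-imidazole-2,5-dione | CN1C(=O)N=C(O[Si](C)(C)C)C1=O | intermediate
21 | pyronaamidine, 4-{[5-(2-hydroxy-3,4-dimethoxybenzyl)-4-(4-methoxybenzyl)-1-methyl-1H-imidazol-2-yl]amino}-1-methyl-1H-imidazole-2,5-dione | COc1ccc(Cc2nc(NC3=NC(=O)N(C)C3=O)n(C)c2Cc2ccc(OC)c(OC)c2O)cc1 | target

**Step count**
Total: 13 steps. Longest linear sequence: 10 steps (steps 1–3 or 4–6, then 7–13).

**Steps most likely to fail**

Step 7. Magnesium insertion into the electron-rich benzylic chloride may be eroded by Wurtz-type homocoupling. The basic Grignard reagent may also deprotonate the benzylic methylene next to the oxime ether instead of adding to the amide. The fallback replaces the Grignard/Weinreb pair by a non-basic organozinc and an acid chloride. It sets out from oxime acid 6 and chloride 4 and comes back to the route at ketone 10. Acid 6 would be silylated on both oxygens (TBSCl, imidazole, DMF) to tert-butyl(dimethyl)silyl (2E)-2-({[tert-butyl(dimethyl)silyl]oxy}imino)-3-(4-methoxyphenyl)propanoate F1. The silyl ester would be converted directly into (2E)-2-({[tert-butyl(dimethyl)silyl]oxy}imino)-3-(4-methoxyphenyl)propanoyl chloride F2 with oxalyl chloride and catalytic DMF in CH2Cl2 at 0 °C. Chloride 4 would be turned into [2-(benzyloxy)-3,4-dimethoxybenzyl]zinc chloride F3 by LiCl-promoted insertion of Zn dust in THF, which should hardly homocouple. Negishi acylation of F2 with F3 under Pd(PPh3)4 (zerovalent palladium) in THF should then give 10.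

Step 11. Oxidative addition into the electron-rich, fully substituted 2-chloroimidazole may be slow, and the basic ring nitrogen may sequester the catalyst, so the coupling could stall or end in hydrodechlorination. The fallback brings in nitrogen by C2 metalation and azide transfer. It sets out from N-oxide 14 (so it also bypasses step 10) and comes back at aminophenol 18. Deoxygenation of 14 with Raney Ni in EtOH at rt should give 5-[2-(benzyloxy)-3,4-dimethoxybenzyl]-4-(4-methoxybenzyl)-1-methyl-1H-imidazole F4. Lithiation with n-BuLi in THF at −78 °C should give the 2-lithio derivative {5-[2-(benzyloxy)-3,4-dimethoxybenzyl]-4-(4-methoxybenzyl)-1-methyl-1H-imidazol-2-yl}lithium F5. Trapping with tosyl azide should give 2-azido-5-[2-(benzyloxy)-3,4-dimethoxybenzyl]-4-(4-methoxybenzyl)-1-methyl-1H-imidazole F6. Hydrogenation (H2, 10% Pd/C, MeOH) would reduce the azide and cleave the benzyl ether in one operation to give 18.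

Step 13. The addition–elimination may stall because the free phenol competes for the activated trione or for the silylating agent, and the electron-rich aminophenol may be oxidised by air at reflux. The fallback keeps the phenol masked through the condensation and makes the deprotection the last step. It sets out from benzyl ether 17 and comes back at the target 21. Amine 17 would be condensed with 20 (19, BSA, MeCN, reflux; then toluene, reflux) to 4-({5-[2-(benzyloxy)-3,4-dimethoxybenzyl]-4-(4-methoxybenzyl)-1-methyl-1H-imidazol-2-yl}amino)-1-methyl-1H-imidazole-2,5-dione (O-benzylpyronaamidine) F7. Hydrogenolysis (H2, 10% Pd/C, EtOAc/MeOH, rt) should then give 21.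

**Further compounds**
F1 | step 7 | tert-butyl(dimethyl)silyl (2E)-2-({[tert-butyl(dimethyl)silyl]oxy}imino)-3-(4-methoxyphenyl)propanoate | COc1ccc(C/C(=N\O[Si](C)(C)C(C)(C)C)C(=O)O[Si](C)(C)C(C)(C)C)cc1
F2 | step 7 | (2E)-2-({[tert-butyl(dimethyl)silyl]oxy}imino)-3-(4-methoxyphenyl)propanoyl chloride | COc1ccc(C/C(=N\O[Si](C)(C)C(C)(C)C)C(Cl)=O)cc1
F3 | step 7 | [2-(benzyloxy)-3,4-dimethoxybenzyl]zinc chloride | COc1ccc(C[Zn]Cl)c(OCc2ccccc2)c1OC
F4 | step 11 | 5-[2-(benzyloxy)-3,4-dimethoxybenzyl]-4-(4-methoxybenzyl)-1-methyl-1H-imidazole | COc1ccc(Cc2ncn(C)c2Cc2ccc(OC)c(OC)c2OCc2ccccc2)cc1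
F5 | step 11 | {5-[2-(benzyloxy)-3,4-dimethoxybenzyl]-4-(4-methoxybenzyl)-1-methyl-1H-imidazol-2-yl}lithium | COc1ccc(Cc2nc([Li])n(C)c2Cc2ccc(OC)c(OC)c2OCc2ccccc2)cc1
F6 | step 11 | 2-azido-5-[2-(benzyloxy)-3,4-dimethoxybenzyl]-4-(4-methoxybenzyl)-1-methyl-1H-imidazole | COc1ccc(Cc2nc(N=[N+]=[N-])n(C)c2Cc2ccc(OC)c(OC)c2OCc2ccccc2)cc1
F7 | step 13 | 4-({5-[2-(benzyloxy)-3,4-dimethoxybenzyl]-4-(4-methoxybenzyl)-1-methyl-1H-imidazol-2-yl}amino)-1-methyl-1H-imidazole-2,5-dione | COc1ccc(Cc2nc(NC3=NC(=O)N(C)C3=O)n(C)c2Cc2ccc(OC)c(OC)c2OCc2ccccc2)cc1
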